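The second intermediate is the molecule to follow before the next run is set: leave the flask longer, or keep the recipe as it stands?

substrate 20 mM; partner 40.0 mM; reagent 50.0 mM; capture agent 2.00 mM; time 15 d

- why nothing more happens at 15 d, or that something still does (all of the substrate has reacted / the reagent has run out first / the partner has run out first / it is still moving)
- amount of target at 15 d, in percent of the substrate charged
- amount of open intermediate at 15 d, in percent of the substrate charged

Substrate and partner could together take 60.0 mM of reagent, and the flask holds 50.0 mM, so reagent is the limiting reagent. Substrate takes reagent 1.75 times as fast as partner does at equal amounts, so this reckoning counts the substrate as converted, which leaves 30.0 mM of reagent to make second intermediate.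

Each molecule of second intermediate then meets a fork. It couples with open intermediate at 0.77 M⁻¹ h⁻¹ times the level of open intermediate, or it is lost, at 0.027 h⁻¹ to side product and, with the capture agent as charged, at 8.20 × 10⁻⁴ h⁻¹ to the capture agent. The two loss rates over the coupling constant give the even-odds level, the amount of open intermediate at which coupling and loss are equally likely: 36.1 mM. The chance of coupling, the selectivity of the fork, is the level over the level plus this figure.

The substrate charge of 20 mM stands below that level. At the full charge the chance is 35.6 %, which on this reckoning gives 10.7 mM of target. Coupling uses up open intermediate, though, so the mean level is nearer 14.7 mM, the chance 28.9 %, and the target 8.66 mM. That is 43.3 % of the substrate, with 56.7 % staying as open intermediate. The half-life of second intermediate against side product, 1.07 d, is far shorter than the 15 d allowed, so the reckoning expects a stopped flask, and the next run need not be left longer.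

The forecast said that the reagent has run out first, and gave target 42 % (38 % to 46 %) and open intermediate 51 % (47 % to 55 %), “with the side reaction slightly ahead”.

In the flask the reagent has run out first, with 0 % of it left at 15.0 d, and target stands at 40.7 % and open intermediate at 52.5 %. The reckoning counted no leftover substrate, and 6.83 % stands unreacted.

    second intermediate + capture agent → trapped intermediate (k1 = 0.41 M⁻¹ h⁻¹)
    second intermediate → side product (k2 = 0.027 h⁻¹)
    reagent + partner → second intermediate (k3 = 3.2 M⁻¹ h⁻¹)
    open intermediate + second intermediate → target (k4 = 0.77 M⁻¹ h⁻¹)
    substrate + reagent → open intermediate (k5 = 5.6 M⁻¹ h⁻¹)

The turning of second intermediate into side product is the main reason that target in this flask stands at 40.7 %; without that step it reaches 91.3 %. At 1.50 d open intermediate in this flask held 12.9 mM, about a third of the even-odds level, a chance of 26.3 %. The neighbour flask with 10 mM of partner ends with 0 % of its partner, so that charge goes through the fork, and the same reckoning from the full substrate charge gives a mean level of 18.2 mM and a chance of 33.5 %. That reckons 16.8 % of the substrate as target, and that neighbour flask gave 16.0 %.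

All constants belong to no real substance, and the outcome is calculated.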